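**Retrosynthetic overview**

1. End game after the ring closure: C-8 methacrylate from the 8-OH (TBS ether), and the α-methylene lactone from its benzenesulfinate adduct by E1cB elimination.
2. The ten-membered carbocycle C-1…C-10 is closed last at C-1–C-2 by a decarboxylative radical addition–β-fragmentation: a primary C-2 radical (from a redox-active ester, CO2 lost) attacks C-1 of a β-sulfonyl enal (PhSO2 lost).
3. Enabling feature: C-1 is the β-carbon of the C-14(=O)–C-10=C-1 enal, whose stable geometry (CHO trans to C-2) is also the cis alkene of the C-1…C-10 ring, and C-2 is an unfunctionalised CH2 two atoms from epoxide carbon C-4, so nerol delivers C-2…C-6 and C-15 plus one carbon that leaves as CO2; the cis-epoxide (C-4/C-5), the trans-lactone (C-6/C-7) and the 8,9-dioxygenation fold the seco chain.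
4. γ-Lactone ring and C-6–C-7: stereospecific allylboration/lactonisation of a Sharpless-derived epoxy aldehyde with a 2-(methoxycarbonyl)allylboronate that carries C-7…C-10, C-14 and C-1.
5. C-8/C-9: proline anti-aldol of 2,2-dimethyl-1,3-dioxan-5-one with a silyl ynal; C-1 by sulfonyl Horner–Wadsworth–Emmons olefination of the C-10 ketone; ring order: epoxide, γ-lactone, ten-membered ring.

Key step: step 17

Remark: C-1 to C-15 are the germacrane positions of the target (C-1=C-10 enal with C-14 as CHO, C-4/C-5 epoxide, C-15 methyl, O-6 lactone with C-11/C-12/C-13, O-8 methacrylate, O-9 acetate). It is assumed that 8–23 can be carried as E/Z mixtures at C-1=C-10 and 18–26 as C-11 epimers, because steps 17 and 18 erase both elements.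

**Step 1**
Reactants: 1 nerol
Product: 2 (2S,3R)-2,3-epoxynerol
Conditions: Ti(OiPr)4 (10 mol%), L-(+)-diethyl tartrate (12 mol%), t-BuOOH, 4 Å MS, CH2Cl2, −20 °C
Reagents that add atoms: tert-butyl hydroperoxide CC(C)(C)OO
Why: Sharpless asymmetric epoxidation touches only the allylic alkene, and the L-(+)-tartrate complex delivers oxygen to the face that gives the (2S,3R) cis-epoxide, which sets C-4 and C-5.

**Step 2**
Reactants: 2 (2S,3R)-2,3-epoxynerol
Product: 3 (2R,3R)-epoxy aldehyde
Conditions: Dess–Martin periodinane, NaHCO3, CH2Cl2, 0 °C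
Reagents that add atoms: none
Why: Buffered Dess–Martin oxidation of the primary epoxy alcohol should give the epoxy aldehyde without touching the epoxide stereocentres.

**Step 3**
Reactants: 4 2,2-dimethyl-1,3-dioxan-5-one; 5 3-(trimethylsilyl)prop-2-ynal
Product: 6 anti aldol (4S,1'S)
Conditions: (S)-proline (30 mol%), DMF, 4 °C
Reagents that add atoms: none
Why: Proline-catalysed enamine aldol reaction, in which the ring-fixed enamine of 4 and the hydrogen-bonded aldehyde pass through the usual chair-like transition state, so catalyst control should give the anti aldol with (S) at C-9 and (S) at C-8.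

**Step 4**
Reactants: 6 anti aldol
Product: 7 8-O-TBS ketone
Conditions: TBSOTf, 2,6-lutidine, CH2Cl2, −78 °C
Reagents that add atoms: tert-butyldimethylsilyl triflate CC(C)(C)[Si](C)(C)OS(=O)(=O)C(F)(F)F
Why: Low-temperature silylation of the β-hydroxy ketone is faster than retro-aldol or epimerisation and later keeps O-8 out of the lactonisation.

**Step 5**
Reactants: 7 8-O-TBS ketone
Product: 8 C-1 vinyl sulfone (E/Z mixture)
Conditions: (EtO)2P(O)CH2SO2Ph, NaH, THF, 0 → 25 °C
Reagents that add atoms: diethyl [(phenylsulfonyl)methyl]phosphonate CCOP(=O)(CS(=O)(=O)c1ccccc1)OCC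
Why: Horner–Wadsworth–Emmons olefination with the preformed, weakly basic sulfonyl phosphonate anion converts the C-10 ketone into the vinyl sulfone faster than it enolises C-9, and the E/Z ratio does not matter because step 17 is stereoconvergent.

**Step 6**
Reactants: 8 C-1 vinyl sulfone
Product: 9 9,14-diol
Conditions: PPTS (cat.), MeOH, 25 °C
Reagents that add atoms: none
Why: Acid-catalysed transketalisation removes the acetonide while no epoxide is yet present; the TBS ether, alkynylsilane and vinyl sulfone are inert.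

**Step 7**
Reactants: 9 9,14-diol
Product: 11 9-O-acetyl 14-O-TBS vinyl sulfone, via 14-O-TBS alcohol 10 (not isolated)
Conditions: TBSCl, imidazole, CH2Cl2, −20 °C; then Ac2O, pyridine, DMAP (cat.), 0 °C
Reagents that add atoms: tert-butyldimethylsilyl chloride CC(C)(C)[Si](C)(C)Cl; acetic anhydride CC(=O)OC(C)=O
Why: Kinetic silylation of the primary allylic alcohol followed by DMAP-catalysed acetylation of the remaining secondary alcohol installs the final C-9 acetate and differentiates O-14.

**Step 8**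
Reactants: 11 9-O-acetyl 14-O-TBS vinyl sulfone
Product: 12 terminal alkyne
Conditions: AgNO3 (10 mol%), acetone/H2O, 25 °C
Reagents that add atoms: none
Why: Silver-catalysed protodesilylation of the alkynylsilane is neutral, so the acetate and both TBS ethers should survive.

**Step 9**
Reactants: 12 terminal alkyne
Product: 13 methyl 2-ynoate
Conditions: PdCl2 (5 mol%), CuCl2 (2.2 equiv), NaOAc (2.2 equiv), CO (1 atm), MeOH, 25 °C
Reagents that add atoms: carbon monoxide [C-]#[O+]; methanol CO
Why: Oxidative alkoxycarbonylation of a terminal alkyne (divalent palladium, CuCl2 as reoxidant) adds C-12 without strong base, which the acetate and the γ-acetoxy vinyl sulfone would not tolerate.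

**Step 10**
Reactants: 13 methyl 2-ynoate
Product: 15 (Z)-2-(pinacolborylmethyl) enoate, via vinylalane 14 (not isolated)
Conditions: i-Bu2AlH (1.1 equiv), HMPA, THF, 0 °C; then ICH2Bpin, 25 °C
Reagents that add atoms: 2-(iodomethyl)-4,4,5,5-tetramethyl-1,3,2-dioxaborolane ICB1OC(C)(C)C(C)(C)O1
Why: Syn hydroalumination of the ynoate with the i-Bu2AlH–HMPA complex puts Al on C-11 and H on C-7, and C-alkylation of the α-alanyl acrylate with the iodomethylboronate retains that geometry, so C-8 ends cis to the ester and trans to CH2B; the conjugated ynoate should react well before the isolated acetate.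

**Step 11**
Reactants: 15 (Z)-2-(pinacolborylmethyl) enoate; 3 (2R,3R)-epoxy aldehyde
Product: 17 trans α-methylene-γ-butyrolactone, via borate adduct 16 (not isolated)
Conditions: toluene, 4 Å MS, 70 °C
Reagents that add atoms: none
Why: Allylboration through a chair Zimmerman–Traxler transition state followed by lactonisation of the borate onto the ester: C-8 trans to CH2B gives the 6,7-anti adduct (trans-lactone), the aldehyde reacts on its Felkin–Anh face (anti to the epoxide C–O, 5,6-anti), and the allyl unit reacts anti to the C-9 branch in the A(1,3)-minimised rotamer, three preferences that coincide for this pair of enantiomers.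

**Step 12**
Reactants: 17 trans α-methylene-γ-butyrolactone
Product: 18 13-phenylsulfonyl lactone
Conditions: PhSO2Na, AcOH, DMF, 25 °C
Reagents that add atoms: sodium benzenesulfinate [Na+].[O-]S(=O)c1ccccc1
Why: Sulfa-Michael addition masks the exocyclic methylene as a radical-inert sulfone at a pH where the epoxide and the hindered vinyl sulfone do not react; the new C-11 centre is irrelevant.

**Step 13**
Reactants: 18 13-phenylsulfonyl lactone
Product: 19 C-14 alcohol
Conditions: HF·pyridine, pyridine, THF, 0 °C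
Reagents that add atoms: none
Why: Buffered fluoride desilylation cleaves the primary allylic TBS ether much faster than the hindered secondary one at O-8.

**Step 14**
Reactants: 19 C-14 alcohol
Product: 20 aldehyde
Conditions: O3, CH2Cl2, −78 °C; then Me2S
Reagents that add atoms: ozone [O-][O+]=O
Why: Ozonolysis with reductive work-up cleaves the only electron-rich alkene (the prenyl terminus); the vinyl sulfone is too electron-poor to react.

**Step 15**
Reactants: 20 aldehyde
Product: 22 N-acyloxyphthalimide, via carboxylic acid 21 (not isolated)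
Conditions: NaClO2, NaH2PO4, 2-methyl-2-butene, t-BuOH/H2O, 0 °C; then N-hydroxyphthalimide, DIC, CH2Cl2, 0 °C
Reagents that add atoms: sodium chlorite [Na+].[O-]Cl=O; N-hydroxyphthalimide ON1C(=O)c2ccccc2C1=O
Why: Pinnick oxidation followed at once by carbodiimide coupling gives the redox-active ester before the 4,5-epoxy acid can lactonise; chlorite does not oxidise the allylic alcohol.

**Step 16**
Reactants: 22 N-acyloxyphthalimide
Product: 23 β-sulfonyl enal
Conditions: Dess–Martin periodinane, NaHCO3, CH2Cl2, 0 °C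
Reagents that add atoms: none
Why: Dess–Martin oxidation of the primary allylic alcohol gives the enal that activates C-1 and leaves the redox-active ester intact.

**Step 17**
Reactants: 23 β-sulfonyl enal
Product: 26 8-O-TBS macrocyclic enal, via C-2 radical 24 (not isolated), via C-10 radical 25 (not isolated)
Conditions: Ru(bpy)3(PF6)2 (2 mol%), Hantzsch ester (1.5 equiv), 2,6-lutidine (2 equiv), degassed CH2Cl2 (0.5 mM), 450 nm LED, 25 °C
Reagents that add atoms: none
Why: Proposed new method: electron transfer from the photoreduced ruthenium complex to the N-acyloxyphthalimide releases CO2 and the nucleophilic primary radical at C-2 (24), which adds to C-1, the sulfonyl-bearing β-carbon of the enal, to give the α-formyl radical at C-10 (25); β-scission of the C-1–S bond then expels PhSO2•, which the Hantzsch ester reduces and protonates, and leaves the C-1=C-10 enal. The closest known reaction types are the photoredox decarboxylative alkenylation of redox-active esters with vinyl sulfones (radical addition–β-sulfonyl fragmentation) and decarboxylative radical macrocyclisation by conjugate addition; their use together as a ring closure is new. The ten-membered carbocycle closes in a 10-endo-trig radical mode (attack at C-10 would give a nine-membered ring and a hindered, non-stabilised radical), helped by the cis-epoxide, the trans-lactone and the 8,9-dioxygenation, which fold the chain. No sp3 centre is created; the C-1=C-10 geometry is set when the planar C-10 radical fragments, the rotamer leading to the trans-cyclodecene being strained, and any minor isomer can equilibrate by reversible conjugate addition of the sulfinate formed, so both vinyl sulfone isomers of 23 should converge on the enal with CHO trans to C-2. The step needs ring closure to outrun hydrogen transfer to 24 (from the Hantzsch ester or by 1,5-shift from C-6–H) and attack on other acceptors; the 0.5 mM concentration slows all bimolecular quenching, the lactone methylene is masked as the sulfone, the methacrylate is not yet present, and the acyloxy-substituted C-6–H is a poor hydrogen donor.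

**Step 18**
Reactants: 26 8-O-TBS macrocyclic enal
Product: 27 8-O-TBS α-methylene lactone
Conditions: DBU (1.05 equiv), CH2Cl2, −20 °C
Reagents that add atoms: none
Why: Retro-sulfa-Michael (E1cB) elimination of benzenesulfinate regenerates the α-methylene lactone and erases C-11; one equivalent of base at low temperature is used so that the enal γ-protons and the C-9 acetate are not engaged.

**Step 19**
Reactants: 27 8-O-TBS α-methylene lactone
Product: 28 C-8 alcohol
Conditions: HF·pyridine, THF, 0 → 25 °C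
Reagents that add atoms: none
Why: Fluoride desilylation of the secondary TBS ether under mildly acidic conditions, which trisubstituted epoxides are known to tolerate.

**Step 20**
Reactants: 28 C-8 alcohol
Product: 29 target CNP0121379.1
Conditions: methacrylic anhydride, Et3N, DMAP (cat.), CH2Cl2, 0 °C
Reagents that add atoms: methacrylic anhydride CC(=C)C(=O)OC(=O)C(C)=C
Why: DMAP-catalysed acylation of the C-8 alcohol at low temperature should be faster than acetyl migration from O-9, and no stereocentre is touched.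

**Compound list**

1 | nerol, (2Z)-3,7-dimethylocta-2,6-dien-1-ol | CC(C)=CCC/C(C)=C\CO | starting material
2 | [(2S,3R)-3-methyl-3-(4-methylpent-3-en-1-yl)oxiran-2-yl]methanol | CC(C)=CCC[C@@]1(C)O[C@H]1CO | intermediate
3 | (2R,3R)-3-methyl-3-(4-methylpent-3-en-1-yl)oxirane-2-carbaldehyde | CC(C)=CCC[C@@]1(C)O[C@H]1C=O | intermediate
4 | 2,2-dimethyl-1,3-dioxan-5-one | CC1(C)OCC(=O)CO1 | starting material
5 | 3-(trimethylsilyl)prop-2-ynal | C[Si](C)(C)C#CC=O | starting material
6 | (4S)-4-[(1S)-1-hydroxy-3-(trimethylsilyl)prop-2-yn-1-yl]-2,2-dimethyl-1,3-dioxan-5-one (C-8 carbinol, C-9 ring CH, C-10 ketone) | C[Si](C)(C)C#C[C@H](O)[C@@H]1OC(C)(C)OCC1=O | intermediate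
7 | (4S)-4-[(1S)-1-(tert-butyldimethylsilyloxy)-3-(trimethylsilyl)prop-2-yn-1-yl]-2,2-dimethyl-1,3-dioxan-5-one | C[Si](C)(C)C#C[C@H](O[Si](C)(C)C(C)(C)C)[C@@H]1OC(C)(C)OCC1=O | intermediate
8 | 5-[(phenylsulfonyl)methylidene]-1,3-dioxane derived from 7 (C-8, C-9 as in 7; E/Z mixture at C-1=C-10) | C[Si](C)(C)C#C[C@H](O[Si](C)(C)C(C)(C)C)[C@@H]1OC(C)(C)OCC1=CS(=O)(=O)c1ccccc1 | intermediate
9 | 9,14-diol: 8-O-TBS, 9-OH, 14-OH, C-1 vinyl sulfone, C-7 silylalkyne | C[Si](C)(C)C#C[C@H](O[Si](C)(C)C(C)(C)C)[C@H](O)C(CO)=CS(=O)(=O)c1ccccc1 | intermediate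
10 | 14-O-TBS ether of 9 (9-OH free) | C[Si](C)(C)C#C[C@H](O[Si](C)(C)C(C)(C)C)[C@H](O)C(CO[Si](C)(C)C(C)(C)C)=CS(=O)(=O)c1ccccc1 | intermediate
11 | 9-O-acetyl-8,14-bis-O-TBS vinyl sulfone with C-7 silylalkyne | C[Si](C)(C)C#C[C@H](O[Si](C)(C)C(C)(C)C)[C@H](OC(C)=O)C(CO[Si](C)(C)C(C)(C)C)=CS(=O)(=O)c1ccccc1 | intermediate
12 | terminal alkyne (C-7≡C-11–H) from 11 | C#C[C@H](O[Si](C)(C)C(C)(C)C)[C@H](OC(C)=O)C(CO[Si](C)(C)C(C)(C)C)=CS(=O)(=O)c1ccccc1 | intermediate
13 | methyl 2-ynoate (C-12 ester on C-11) | COC(=O)C#C[C@H](O[Si](C)(C)C(C)(C)C)[C@H](OC(C)=O)C(CO[Si](C)(C)C(C)(C)C)=CS(=O)(=O)c1ccccc1 | intermediate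
14 | methyl (E)-2-(diisobutylalanyl)-2-enoate (Al on C-11, C-8 cis to the ester) | COC(=O)/C([Al](CC(C)C)CC(C)C)=C\[C@H](O[Si](C)(C)C(C)(C)C)[C@H](OC(C)=O)C(CO[Si](C)(C)C(C)(C)C)=CS(=O)(=O)c1ccccc1 | intermediate
15 | methyl (Z)-2-[(pinacolboryl)methyl]-2-enoate (allylboronate; C-8 cis to the ester, trans to CH2B) | COC(=O)/C(CB1OC(C)(C)C(C)(C)O1)=C\[C@H](O[Si](C)(C)C(C)(C)C)[C@H](OC(C)=O)C(CO[Si](C)(C)C(C)(C)C)=CS(=O)(=O)c1ccccc1 | intermediate
16 | O-6 pinacolborate of the 6,7-anti homoallylic alcohol (methyl ester not yet lactonised) | CC(C)=CCC[C@@]1(C)O[C@H]1[C@@H](OB1OC(C)(C)C(C)(C)O1)[C@H](C(=C)C(=O)OC)[C@H](O[Si](C)(C)C(C)(C)C)[C@H](OC(C)=O)C(CO[Si](C)(C)C(C)(C)C)=CS(=O)(=O)c1ccccc1 | intermediate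
17 | seco trans α-methylene-γ-butyrolactone (4,5-epoxide, 8-O-TBS, 9-OAc, 14-O-TBS, C-1 sulfone, prenyl tail) | CC(C)=CCC[C@@]1(C)O[C@H]1[C@H]1OC(=O)C(=C)[C@@H]1[C@H](O[Si](C)(C)C(C)(C)C)[C@H](OC(C)=O)C(CO[Si](C)(C)C(C)(C)C)=CS(=O)(=O)c1ccccc1 | intermediate
18 | 13-(phenylsulfonyl) adduct of 17 (C-11 epimers) | CC(C)=CCC[C@@]1(C)O[C@H]1[C@H]1OC(=O)C(CS(=O)(=O)c2ccccc2)[C@@H]1[C@H](O[Si](C)(C)C(C)(C)C)[C@H](OC(C)=O)C(CO[Si](C)(C)C(C)(C)C)=CS(=O)(=O)c1ccccc1 | intermediate
19 | C-14 alcohol from 18 | CC(C)=CCC[C@@]1(C)O[C@H]1[C@H]1OC(=O)C(CS(=O)(=O)c2ccccc2)[C@@H]1[C@H](O[Si](C)(C)C(C)(C)C)[C@H](OC(C)=O)C(CO)=CS(=O)(=O)c1ccccc1 | intermediate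
20 | aldehyde from cleavage of the prenyl alkene (3-oxopropyl on C-4) | O=CCC[C@@]1(C)O[C@H]1[C@H]1OC(=O)C(CS(=O)(=O)c2ccccc2)[C@@H]1[C@H](O[Si](C)(C)C(C)(C)C)[C@H](OC(C)=O)C(CO)=CS(=O)(=O)c1ccccc1 | intermediate
21 | carboxylic acid from 20 (2-carboxyethyl on C-4) | OC(=O)CC[C@@]1(C)O[C@H]1[C@H]1OC(=O)C(CS(=O)(=O)c2ccccc2)[C@@H]1[C@H](O[Si](C)(C)C(C)(C)C)[C@H](OC(C)=O)C(CO)=CS(=O)(=O)c1ccccc1 | intermediate
22 | N-acyloxyphthalimide of 21 | O=C(CC[C@@]1(C)O[C@H]1[C@H]1OC(=O)C(CS(=O)(=O)c2ccccc2)[C@@H]1[C@H](O[Si](C)(C)C(C)(C)C)[C@H](OC(C)=O)C(CO)=CS(=O)(=O)c1ccccc1)ON1C(=O)c2ccccc2C1=O | intermediate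
23 | β-sulfonyl enal (C-14 aldehyde) with the redox-active ester | O=C(CC[C@@]1(C)O[C@H]1[C@H]1OC(=O)C(CS(=O)(=O)c2ccccc2)[C@@H]1[C@H](O[Si](C)(C)C(C)(C)C)[C@H](OC(C)=O)C(C=O)=CS(=O)(=O)c1ccccc1)ON1C(=O)c2ccccc2C1=O | intermediate
24 | primary radical at C-2 after loss of CO2 and phthalimide from 23 | [CH2]C[C@@]1(C)O[C@H]1[C@H]1OC(=O)C(CS(=O)(=O)c2ccccc2)[C@@H]1[C@H](O[Si](C)(C)C(C)(C)C)[C@H](OC(C)=O)C(C=O)=CS(=O)(=O)c1ccccc1 | intermediate
25 | ring-closed α-formyl radical at C-10 (C-1 still bears the sulfonyl group) | CC(C)(C)[Si](C)(C)O[C@H]1[C@H]2C(CS(=O)(=O)c3ccccc3)C(=O)O[C@@H]2[C@@H]2O[C@]2(C)CCC(S(=O)(=O)c2ccccc2)[C](C=O)[C@H]1OC(C)=O | intermediate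
26 | macrocyclic enal: 8-O-TBS, 9-OAc, 4,5-epoxide, 13-(phenylsulfonyl) lactone (C-11 epimers) | CC(C)(C)[Si](C)(C)O[C@H]1[C@H]2C(CS(=O)(=O)c3ccccc3)C(=O)O[C@@H]2[C@@H]2O[C@]2(C)CC/C=C(/C=O)[C@H]1OC(C)=O | intermediate
27 | 8-O-TBS ether of the 8-desacyl target (α-methylene lactone restored) | CC(C)(C)[Si](C)(C)O[C@H]1[C@H]2C(=C)C(=O)O[C@@H]2[C@@H]2O[C@]2(C)CC/C=C(/C=O)[C@H]1OC(C)=O | intermediate
28 | 8-hydroxy compound (8-desmethacryloyl target) | O[C@H]1[C@H]2C(=C)C(=O)O[C@@H]2[C@@H]2O[C@]2(C)CC/C=C(/C=O)[C@H]1OC(C)=O | intermediate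
29 | CNP0121379.1 (9-acetoxy-4,5-epoxy-8-methacryloyloxy-14-oxo germacranolide) | C=C(C)C(=O)O[C@H]1[C@H]2C(=C)C(=O)O[C@@H]2[C@@H]2O[C@]2(C)CC/C=C(/C=O)[C@H]1OC(C)=O | target

**Totals**

Total step count: 20.
Longest linear sequence: 18 steps (steps 3–20); steps 1–2 make the epoxy aldehyde 3.

**Three steps most likely to fail**

Step 17 (Proposed new method). What may go wrong: ring closure of the C-2 radical is slow, so hydrogen transfer to it (from the Hantzsch ester or by 1,5-shift from C-6–H) or electron transfer to the sulfonyl enal takes over. Fallback, by known chemistry (tin hydride radical macrocyclisation onto an activated alkene, with ipso-substitution of a vinyl sulfone by an alkyl radical): it sets out from 18. Ozonolysis (O3; Me2S) should give aldehyde F1, Pinnick oxidation acid F2, and iododecarboxylation (PhI(OAc)2, I2, visible light) the primary iodide F3. HF·pyridine/pyridine should then give alcohol F4 and Dess–Martin oxidation the iodo enal F5. Slow addition of Bu3SnH/AIBN to F5 in benzene at 80 °C (1 mM) generates the same C-2 radical by iodine abstraction, with no photocatalyst or electron donor present, and should close the ring with loss of the sulfonyl group, so the route is rejoined at 26.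

Step 11. What may go wrong: the ester-deactivated allylboronate adds too slowly, so the epoxy aldehyde decomposes on prolonged heating, or facial selectivity on the allyl unit is poor. Fallback: it sets out from 15. KHF2 in aqueous methanol should give the potassium allyltrifluoroborate F6, which adds to 3 at 25 °C under phase-transfer conditions (Bu4NI cat., CH2Cl2/H2O) through the same chair transition state to give hydroxy ester F7. 2-Hydroxypyridine in toluene at 60 °C then lactonises F7, and the route is rejoined at 17.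

Step 15. What may go wrong: the free 4,5-epoxy acid 21 opens its own epoxide (5-exo attack of the carboxyl group at C-4) before it is esterified. Fallback: it sets out from aldehyde 20 and bypasses the acid. Oxidative coupling of the aldehyde C–H with N-hydroxyphthalimide (PhI(OAc)2, EtOAc, 25 °C, through the acyl radical and the phthalimide-N-oxyl radical) should give 22 directly, where the route is rejoined; this fallback makes no new compound (F0).

**Further compounds**

F1 | step 17 | aldehyde from ozonolysis of 18 (14-O-TBS retained) | O=CCC[C@@]1(C)O[C@H]1[C@H]1OC(=O)C(CS(=O)(=O)c2ccccc2)[C@@H]1[C@H](O[Si](C)(C)C(C)(C)C)[C@H](OC(C)=O)C(CO[Si](C)(C)C(C)(C)C)=CS(=O)(=O)c1ccccc1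
F2 | step 17 | carboxylic acid from F1 | OC(=O)CC[C@@]1(C)O[C@H]1[C@H]1OC(=O)C(CS(=O)(=O)c2ccccc2)[C@@H]1[C@H](O[Si](C)(C)C(C)(C)C)[C@H](OC(C)=O)C(CO[Si](C)(C)C(C)(C)C)=CS(=O)(=O)c1ccccc1
F3 | step 17 | primary iodide at C-2 | ICC[C@@]1(C)O[C@H]1[C@H]1OC(=O)C(CS(=O)(=O)c2ccccc2)[C@@H]1[C@H](O[Si](C)(C)C(C)(C)C)[C@H](OC(C)=O)C(CO[Si](C)(C)C(C)(C)C)=CS(=O)(=O)c1ccccc1
F4 | step 17 | C-14 alcohol of the iodide | ICC[C@@]1(C)O[C@H]1[C@H]1OC(=O)C(CS(=O)(=O)c2ccccc2)[C@@H]1[C@H](O[Si](C)(C)C(C)(C)C)[C@H](OC(C)=O)C(CO)=CS(=O)(=O)c1ccccc1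
F5 | step 17 | iodo β-sulfonyl enal | ICC[C@@]1(C)O[C@H]1[C@H]1OC(=O)C(CS(=O)(=O)c2ccccc2)[C@@H]1[C@H](O[Si](C)(C)C(C)(C)C)[C@H](OC(C)=O)C(C=O)=CS(=O)(=O)c1ccccc1
F6 | step 11 | potassium allyltrifluoroborate from 15 | COC(=O)/C(C[B-](F)(F)F)=C\[C@H](O[Si](C)(C)C(C)(C)C)[C@H](OC(C)=O)C(CO[Si](C)(C)C(C)(C)C)=CS(=O)(=O)c1ccccc1.[K+]
F7 | step 11 | 6,7-anti hydroxy ester (homoallylic alcohol before lactonisation) | CC(C)=CCC[C@@]1(C)O[C@H]1[C@@H](O)[C@H](C(=C)C(=O)OC)[C@H](O[Si](C)(C)C(C)(C)C)[C@H](OC(C)=O)C(CO[Si](C)(C)C(C)(C)C)=CS(=O)(=O)c1ccccc1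
F0 | step 15 | none | none
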